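**Plan**
Retrosynthesis: the C6 ketone is traced back to a C6 methyl enol ether plus a C7a mixed ketal. The O–CH3 and C5–allyl bonds at the quaternary C5 are then cut, which uncovers a C5 ketone. This quinone monoketal is traced back to a phenol, and finally O1–C2 and C3a–C3 are cut together.
Enabling feature: in ring A (C3a, C4, C5, C6, C7, C7a), the O1-bearing C7a and the quaternary C5 are para to each other and both at carbonyl level. C6 and C7 carry the other two oxygens, and C3a–C4 is the only free edge. Ring A is therefore a masked 2,3-dimethoxy-1,4-benzoquinone in which C5=O makes C3a electrophilic and C7a=O supplies O1.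
Forward: ring B (O1, C2, C3, C3a, C7a) is closed first by a formal [3+2] union of the quinone with (E)-isoelemicin, and ring A emerges as a phenol. Ring A is then re-oxidised to the quinone monoketal, allylated at C5, O-methylated and unmasked.
Stereochemistry: C3 (absolute) comes from a titanium TADDOLate, C2 is set trans to C3 by the E-alkene, and C5 comes from a chiral allylsilver reagent. The C7a centre is temporary.

Key step: step 3

Assumption: the sense of induction of TADDOL in step 3 is assigned by analogy; both antipodes are commercial, so a wrong sense is corrected by exchanging the antipode. Both antipodes of DIFLUORPHOS are also commercial, and in step 5 whichever delivers the drawn C5 configuration is taken.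

Step 1
Reactants: 1 5-bromo-1,2,3-trimethoxybenzene; 2 (E)-prop-1-en-1-ylboronic acid pinacol ester
Product: 3 (E)-isoelemicin [(E)-1,2,3-trimethoxy-5-(prop-1-en-1-yl)benzene]
Conditions: PdCl2(dppf) (cat.), K2CO3, 1,4-dioxane/H2O, 85 °C
Reagents that add atoms: none
Why: Suzuki–Miyaura coupling of an aryl bromide with an alkenylboronate keeps the alkene geometry, so the pure E-alkene needed for the trans ring should result.

Step 2
Reactants: 4 2,3-dimethoxyphenol
Product: 5 2,3-dimethoxy-1,4-benzoquinone
Conditions: (KSO3)2NO, KH2PO4 buffer, H2O/acetone, rt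
Reagents that add atoms: potassium nitrosodisulfonate (KSO3)2NO, [K+].[K+].[O]N(S(=O)(=O)[O-])S(=O)(=O)[O-]
Why: Teuber oxidation of a phenol with a free para position delivers the p-quinone, and the two methoxy groups are untouched by the radical oxidant.

Step 3
Reactants: 5 2,3-dimethoxy-1,4-benzoquinone; 3 (E)-isoelemicin
Product: 6 (2S,3S)-6,7-dimethoxy-3-methyl-2-(3,4,5-trimethoxyphenyl)-2,3-dihydro-1-benzofuran-5-ol
Conditions: TiCl2(OiPr)2 + (4R,5R)-TADDOL (premixed, 4 Å MS, toluene, rt), then 5, then 3, CH2Cl2/toluene, −78 → −20 °C; sat. aq. NaHCO3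
Reagents that add atoms: none
Why: Tetravalent titanium binds the C1 carbonyl oxygen and the neighbouring 2-methoxy oxygen of 5 as a five-membered chelate and polarises the unsubstituted C5=C6 bond, so the methyl-bearing alkene carbon of 3 attacks C5 (the future C3a) and leaves a benzylic cation, stabilised by the trimethoxyphenyl ring, beside a titanium dienolate. The oxygen of the second carbonyl (C4=O, the future O1 on C7a) captures this cation and closes ring B in a formally 5-exo-trig mode, and loss of the C3a proton aromatises ring A, which makes the sequence irreversible. The closest known reaction type is the Lewis-acid-promoted formal [3+2] cycloaddition of 2-alkoxy-1,4-benzoquinones with (E)-1-propenylarenes, for which titanium TADDOLate promoters are known to give enantioenriched trans-2-aryl-3-methyl-2,3-dihydrobenzofuran-5-ols. C3 is set by the TADDOLate, whose pseudo-axial phenyl groups leave one face of the chelated quinone open, so that the alkene, stacked aryl-endo over that face, bonds through one enantioface only; C2 follows from C3, because suprafacial closure carries the E geometry over and the trans ring is also the more stable one. Regioselectivity needs no control, since the mirror symmetry of 5 makes both chelation sites and both free ring carbons equivalent, and the polarity of the alkene decides which carbon bonds to carbon and which to oxygen. The step needs periselectivity against [2+2] and [5+2] closure of the same zwitterion, and warming secures it, because those adducts reopen at the benzylic bond while aromatisation drains the [3+2] channel.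

Step 4
Reactants: 6 (2S,3S)-dihydrobenzofuran-5-ol
Product: 7 (2S,3S,7aR)-6,7,7a-trimethoxy-3-methyl-2-(3,4,5-trimethoxyphenyl)-3,7a-dihydro-1-benzofuran-5(2H)-one
Conditions: PhI(OAc)2, MeOH, 0 °C
Reagents that add atoms: methanol, CO
Why: Oxidative dearomatisation of a 4-alkoxyphenol by a trivalent iodine reagent gives a phenoxenium ion that MeOH traps at the O1-bearing para carbon C7a (p-quinone monoketal formation), expected mainly anti to the C2 aryl group; this centre is erased in step 7, and even ortho trapping at C6 would converge on the same target through steps 5 to 7.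

Step 5
Reactants: 7 quinone monoketal
Product: 8 (2S,3S,5R,7aR)-5-allyl-6,7,7a-trimethoxy-3-methyl-2-(3,4,5-trimethoxyphenyl)-2,3,5,7a-tetrahydro-1-benzofuran-5-ol
Conditions: AgF (cat.), DIFLUORPHOS (cat.; the antipode that gives (5R)-8), CH2=CHCH2Si(OMe)3, MeOH, THF, −78 → −40 °C; Et3N-deactivated silica
Reagents that add atoms: allyltrimethoxysilane, C=CC[Si](OC)(OC)OC
Why: Catalytic asymmetric Sakurai–Hosomi allylation of a conjugated cyclic ketone, in which the diphosphine-bound allylsilver species adds 1,2 to the only carbonyl group and sets C5 under reagent control by telling the C4–H flank from the C6–OMe flank, the C2 and C3 centres being too remote to interfere.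

Step 6
Reactants: 8 tertiary carbinol
Product: 9 (2S,3S,5R,7aR)-5-allyl-5,6,7,7a-tetramethoxy-3-methyl-2-(3,4,5-trimethoxyphenyl)-2,3,5,7a-tetrahydro-1-benzofuran
Conditions: KN(SiMe3)2, THF, −78 °C; MeOTf, −78 °C
Reagents that add atoms: methyl trifluoromethanesulfonate, COS(=O)(=O)C(F)(F)F
Why: Williamson-type O-methylation of the tertiary potassium alkoxide at low temperature, where capture by MeOTf outruns the anionic oxy-Cope shift open to this 1,5-dien-3-olate, and no stereocentre is touched.

Step 7
Reactants: 9 quinol ether ketal
Product: 11 (2S,3S,5R)-5-allyl-5,7-dimethoxy-3-methyl-2-(3,4,5-trimethoxyphenyl)-2,3-dihydro-1-benzofuran-6(5H)-one (target), via O-methyl oxocarbenium ion 10 (not isolated)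
Conditions: p-TsOH·H2O (cat.), acetone/H2O, 0 °C → rt
Reagents that add atoms: water, O
Why: Ketal hydrolysis with 1,3-carbonyl transposition, in which C7a ionises first because its cation is stabilised directly by O1 and vinylogously by the 6-methoxy group, and water then adds at C6 of 10 and expels MeOH; this unveils the C6 ketone with the C7=C7a and C3a=C4 bonds and removes the temporary C7a centre while C2, C3 and C5 stay untouched.

**Compound list**
1 | 5-bromo-1,2,3-trimethoxybenzene | COc1cc(Br)cc(OC)c1OC | starting material
2 | (E)-prop-1-en-1-ylboronic acid pinacol ester | C/C=C/B1OC(C)(C)C(C)(C)O1 | starting material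
3 | (E)-isoelemicin | C/C=C/c1cc(OC)c(OC)c(OC)c1 | intermediate
4 | 2,3-dimethoxyphenol | COc1cccc(O)c1OC | starting material
5 | 2,3-dimethoxy-1,4-benzoquinone | COC1=C(OC)C(=O)C=CC1=O | intermediate
6 | (2S,3S)-6,7-dimethoxy-3-methyl-2-(3,4,5-trimethoxyphenyl)-2,3-dihydro-1-benzofuran-5-ol | Oc1cc2c(c(OC)c1OC)O[C@H](c1cc(OC)c(OC)c(OC)c1)[C@H]2C | intermediate
7 | (2S,3S,7aR)-6,7,7a-trimethoxy-3-methyl-2-(3,4,5-trimethoxyphenyl)-3,7a-dihydro-1-benzofuran-5(2H)-one | O=C1C=C2[C@](OC)(C(OC)=C1OC)O[C@H](c1cc(OC)c(OC)c(OC)c1)[C@H]2C | intermediate
8 | (2S,3S,5R,7aR)-5-allyl-6,7,7a-trimethoxy-3-methyl-2-(3,4,5-trimethoxyphenyl)-2,3,5,7a-tetrahydro-1-benzofuran-5-ol | C=CC[C@@]1(O)C=C2[C@](OC)(C(OC)=C1OC)O[C@H](c1cc(OC)c(OC)c(OC)c1)[C@H]2C | intermediate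
9 | (2S,3S,5R,7aR)-5-allyl-5,6,7,7a-tetramethoxy-3-methyl-2-(3,4,5-trimethoxyphenyl)-2,3,5,7a-tetrahydro-1-benzofuran | C=CC[C@@]1(OC)C=C2[C@](OC)(C(OC)=C1OC)O[C@H](c1cc(OC)c(OC)c(OC)c1)[C@H]2C | intermediate
10 | O-methyl oxocarbenium ion (the 6-O-methylated target cation) | C=CC[C@@]1(OC)C=C2C(=C(OC)C1=[O+]C)O[C@H](c1cc(OC)c(OC)c(OC)c1)[C@H]2C | intermediate
11 | (2S,3S,5R)-5-allyl-5,7-dimethoxy-3-methyl-2-(3,4,5-trimethoxyphenyl)-2,3-dihydro-1-benzofuran-6(5H)-one | C=CC[C@@]1(OC)C=C2C(=C(OC)C1=O)O[C@H](c1cc(OC)c(OC)c(OC)c1)[C@H]2C | target

Total step count: 7. Longest linear sequence: 6 (steps 1, 3, 4, 5, 6, 7, or equally steps 2 to 7).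

**Steps most likely to fail**

Step 5. The facial discrimination at the flat dienone carbonyl may be poor, because its two flanks differ only by H against OMe. The addition may also be sluggish, because the carbonyl is deactivated as a vinylogous ester. The fallback gives up reagent control. It sets out from 7, to which CH2=CHCH2MgBr (THF, −78 °C) adds 1,2 without facial bias. This gives 8 together with the C5-epimeric carbinol F1. Since C2 and C3 are already enantiopure, the two are diastereomers and are separated on Et3N-deactivated silica. The route is rejoined at 8.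

Step 3. The enantiofacial control of the chiral chelate may erode, or the zwitterion may be held up in the [2+2] channel. The fallback replaces asymmetric promotion by resolution. It sets out from 3 and 5, which are joined with the achiral promoter TiCl4/Ti(OiPr)4 in CH2Cl2. The mixture is warmed until all material has funnelled to the aromatic trans product. This gives 6 together with the enantiomeric dihydrobenzofuranol F2. The two are separated by preparative chromatography on a polysaccharide chiral stationary phase, and the route is rejoined at 6.

Step 7. Water may capture the cation at C7a instead of C6, which opens ring B. With acid that is too strong, ionisation at the doubly allylic C5 may compete. The fallback splits the step in two. It sets out from 9, which is hydrolysed on purpose with aqueous AcOH/THF at 0 °C to the ring-opened hydroxy dienone F3, and this is isolated. In a separate, water-poor operation (camphorsulfonic acid cat., toluene, 40 °C, MeOH distilled off) the C2 hydroxyl adds to the C7a carbonyl. The vinylogous ester is then transposed with loss of MeOH, and the C2–O bond is never broken. The route is rejoined at 11.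

**Further compounds**
F1 | step 5 | (2S,3S,5S,7aR)-5-allyl-6,7,7a-trimethoxy-3-methyl-2-(3,4,5-trimethoxyphenyl)-2,3,5,7a-tetrahydro-1-benzofuran-5-ol | C=CC[C@]1(O)C=C2[C@](OC)(C(OC)=C1OC)O[C@H](c1cc(OC)c(OC)c(OC)c1)[C@H]2C
F2 | step 3 | (2R,3R)-6,7-dimethoxy-3-methyl-2-(3,4,5-trimethoxyphenyl)-2,3-dihydro-1-benzofuran-5-ol | Oc1cc2c(c(OC)c1OC)O[C@@H](c1cc(OC)c(OC)c(OC)c1)[C@@H]2C
F3 | step 7 | (4R)-4-allyl-6-[(1S,2S)-1-hydroxy-1-(3,4,5-trimethoxyphenyl)propan-2-yl]-2,3,4-trimethoxycyclohexa-2,5-dien-1-one | C=CC[C@@]1(OC)C=C([C@H](C)[C@H](O)c2cc(OC)c(OC)c(OC)c2)C(=O)C(OC)=C1OC
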